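Ring A is cut at two bonds: chain-bearing carbon to bridge-bearing carbon, and the CH beside the methoxy carbon to the future phenol carbon. The run left over, C(arylethyl)–CH–C(OMe)–CH, is C6–C5–C4–C3 of a 4-methoxy-2-pyrone; the two missing carbons are an alkyne. Heating the 6-(arylethyl)pyrone with the ethynyl ketone of ring B (all phenols as benzyl ethers) forms both bonds, expels carbon dioxide, aromatises ring A and joins the bibenzyl halves as a benzophenone. The ring A hydroxyl follows by carbinol-tethered iridium C–H silylation and peroxide oxidation, sparing the electron-rich rings; one hydrogenolysis finishes.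

Key step: step 10

Assumption: O-benzylvanillin is taken as a catalogue chemical (one benzylation from vanillin); every carbinol or bridgehead centre met on the way is racemic and is erased before the achiral target.

Step 1
Reactants: 1 4-(benzyloxy)-3-methoxybenzaldehyde (O-benzylvanillin)
Product: 2 [4-(benzyloxy)-3-methoxyphenyl]methanol
Conditions: NaBH4, MeOH, 0 °C
Reagents that add atoms: none
Why: Borohydride reduction of an aromatic aldehyde is chemoselective and leaves both aryl ethers untouched.

Step 2
Reactants: 2 [4-(benzyloxy)-3-methoxyphenyl]methanol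
Product: 3 1-(benzyloxy)-4-(bromomethyl)-2-methoxybenzene (O-benzylvanillyl bromide)
Conditions: PBr3, Et2O, 0 °C
Reagents that add atoms: phosphorus tribromide, BrP(Br)Br
Why: Bromide displaces the phosphite ester of a primary, donor-activated benzylic alcohol (SN2) rapidly at 0 °C, and the labile bromide is used at once.

Step 3
Reactants: 4 4-methoxy-6-methyl-2H-pyran-2-one; 3 O-benzylvanillyl bromide
Product: 6 arylethylpyrone 6-{2-[4-(benzyloxy)-3-methoxyphenyl]ethyl}-4-methoxy-2H-pyran-2-one, via lithiated pyrone 5 (not isolated)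
Conditions: LiN(iPr)2, THF–DMPU, −78 °C; then 3, −78 to −20 °C
Reagents that add atoms: lithium diisopropylamide, [Li]N(C(C)C)C(C)C (its lithium sits only in 5)
Why: Lateral (vinylogous) deprotonation of the C6 methyl group gives the extended lithium dienolate, which is alkylated at its exocyclic carbon by the reactive benzylic bromide (SN2), the established entry to 6-(2-arylethyl)-4-methoxy-2-pyrones.

Step 4
Reactants: 1 O-benzylvanillin
Product: 7 1-(benzyloxy)-4-ethenyl-2-methoxybenzene (4-benzyloxy-3-methoxystyrene)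
Conditions: Ph3PCH3Br, KOtBu, THF, 0 °C to rt
Reagents that add atoms: methyltriphenylphosphonium bromide, C[P+](c1ccccc1)(c1ccccc1)c1ccccc1.[Br-]
Why: Wittig methylenation of a non-enolisable aromatic aldehyde is reliable and tolerates the ethers.

Step 5
Reactants: 8 4-bromo-2,6-difluorobenzaldehyde
Product: 9 2-(benzyloxy)-4-bromo-6-fluorobenzaldehyde
Conditions: BnOH, NaH, THF, 0 °C
Reagents that add atoms: benzyl alcohol, OCc1ccccc1
Why: In this nucleophilic aromatic substitution (addition–elimination) fluoride ortho to the formyl group leaves far faster than the para bromide, and the first alkoxy group deactivates the ring enough to stop at mono-substitution at 0 °C.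

Step 6
Reactants: 9 2-(benzyloxy)-4-bromo-6-fluorobenzaldehyde
Product: 10 2-(benzyloxy)-4-bromo-6-methoxybenzaldehyde
Conditions: NaOMe, MeOH–THF, 65 °C
Reagents that add atoms: sodium methoxide, C[O-].[Na+]
Why: The slower second nucleophilic aromatic substitution is given to the small, cheap nucleophile in excess, and the remaining formyl-activated fluoride is still a much better leaving group than bromide or benzyloxide.

Step 7
Reactants: 7 4-benzyloxy-3-methoxystyrene; 10 2-(benzyloxy)-4-bromo-6-methoxybenzaldehyde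
Product: 12 ring B aldehyde 2-(benzyloxy)-4-{2-[4-(benzyloxy)-3-methoxyphenyl]ethyl}-6-methoxybenzaldehyde, via B-alkyl-9-BBN borane 11 (not isolated)
Conditions: 7 (slight excess), 9-BBN-H, THF, 0 °C to rt; then 10, PdCl2(dppf) (cat., dppf = 1,1'-bis(diphenylphosphino)ferrocene), K3PO4, DMF–H2O, 60 °C
Reagents that add atoms: 9-borabicyclo[3.3.1]nonane, B1C2CCCC1CCC2 (boron and its bicycle sit only in 11)
Why: Anti-Markovnikov hydroboration followed by B-alkyl Suzuki–Miyaura coupling at the unhindered, formyl-activated C–Br bond installs the saturated CH2CH2 link directly, so no hydrogenation is needed while benzyl ethers are present, and all B–H is consumed before the aldehyde enters the flask.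

Step 8
Reactants: 12 ring B aldehyde; 13 ethynylmagnesium bromide
Product: 14 1-{2-(benzyloxy)-4-[2-(4-benzyloxy-3-methoxyphenyl)ethyl]-6-methoxyphenyl}prop-2-yn-1-ol (racemic)
Conditions: THF, 0 °C to rt; then H2O (neutral work-up)
Reagents that add atoms: none
Why: 1,2-Addition of an alkynyl Grignard reagent to the aldehyde is straightforward, and the new carbinol centre needs no control because it is oxidised away in the next step.

Step 9
Reactants: 14 propargylic alcohol
Product: 15 ring B ethynyl ketone 1-{2-(benzyloxy)-4-[2-(4-benzyloxy-3-methoxyphenyl)ethyl]-6-methoxyphenyl}prop-2-yn-1-one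
Conditions: MnO2, CH2Cl2, rt
Reagents that add atoms: none
Why: MnO2 oxidises the doubly activated (benzylic and propargylic) alcohol under neutral conditions that spare the terminal alkyne and all ethers.

Step 10
Reactants: 6 arylethylpyrone; 15 ring B ethynyl ketone
Product: 17 benzophenone {2-(benzyloxy)-4-[2-(4-benzyloxy-3-methoxyphenyl)ethyl]-6-methoxyphenyl}{2-[2-(4-benzyloxy-3-methoxyphenyl)ethyl]-4-methoxyphenyl}methanone, via bridged bicyclic lactone 16 (not isolated)
Conditions: 6 (2 equiv), BHT (cat.), o-dichlorobenzene, 170 °C, Ar, slow addition of 15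
Reagents that add atoms: none
Why: The pyrone serves as the 4π partner (C3=C4–C5=C6) and the ynone as the 2π partner in a concerted, asynchronous normal-demand Diels–Alder addition to the 2-oxabicyclo[2.2.2]octadienone 16, whose lactone bridge leaves at once as carbon dioxide by retro-[4+2] and uncovers the benzene ring. The closest known chemistry is the thermal cycloaddition–decarboxylation of 4-methoxy-6-methyl-2-pyrone and other 6-alkyl pyrones with propiolates, acetylenedicarboxylates and acetylenic ketones, which gives 4-methoxy-2-alkylbenzoyl compounds. Ring A is closed by an intermolecular [4+2] cycloaddition in which both new sigma bonds, C6 to the acyl-bearing alkyne carbon and C3 to the terminal alkyne carbon, form in one event. No stereocentre survives, because the two bridgehead centres of racemic 16 become sp2 on decarboxylation. The step needs regioselectivity, which matched polarity secures: the 4-methoxy group and the ring oxygen both push electron density to C3, so C3 pairs with the electrophilic terminal carbon of the ynone and the carbonyl ends up ortho to the chain and para to methoxy. Chemoselectivity rests on the ynone being the only activated 2π system, and the benzyl ether ortho to the carbonyl keeps the ring B oxygen from adding to the triple bond to form a chromone.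

Step 11
Reactants: 17 benzophenone
Product: 19 benzoxasilole 3-{2-(benzyloxy)-4-[2-(4-benzyloxy-3-methoxyphenyl)ethyl]-6-methoxyphenyl}-4-[2-(4-benzyloxy-3-methoxyphenyl)ethyl]-1,1-diethyl-6-methoxy-1,3-dihydro-2,1-benzoxasilole (racemic), via diethylhydridosilyl ether 18 (not isolated)
Conditions: Et2SiH2, [Ir(cod)OMe]2 (cat.), THF, rt to 50 °C; evaporate; [Ir(cod)OMe]2 (cat.), 1,10-phenanthroline (cat.), norbornene, THF, 100 °C, sealed tube
Reagents that add atoms: diethylsilane, CC[SiH2]CC
Why: Iridium-catalysed ketone hydrosilylation followed by hydroxyl-directed dehydrogenative ortho C–H silylation closes the five-membered Si–O ring at the only ortho C–H within reach (both ortho sites of ring B and the other one of ring A are substituted) without any oxidant that could attack the ether rings, and the racemic carbinol centre is deleted in step 13.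

Step 12
Reactants: 19 benzoxasilole
Product: 20 2-{[2-(benzyloxy)-4-[2-(4-benzyloxy-3-methoxyphenyl)ethyl]-6-methoxyphenyl](hydroxy)methyl}-3-[2-(4-benzyloxy-3-methoxyphenyl)ethyl]-5-methoxyphenol (racemic)
Conditions: H2O2 (30 % aq.), KHCO3, THF–MeOH, rt
Reagents that add atoms: hydrogen peroxide, OO
Why: In this Tamao–Fleming oxidation the oxygen-bearing, strained silicon takes up hydroperoxide and the aryl group migrates from silicon to oxygen at the same ring carbon, under buffered conditions that leave aryl ethers alone and do not touch the racemic carbinol centre.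

Step 13
Reactants: 20 hydroxybenzhydrol
Product: 21 target 2-{[2-hydroxy-4-[2-(4-hydroxy-3-methoxyphenyl)ethyl]-6-methoxyphenyl]methyl}-3-[2-(4-hydroxy-3-methoxyphenyl)ethyl]-5-methoxyphenol
Conditions: H2 (1–4 bar), Pd/C, EtOAc–EtOH, AcOH (cat.), rt
Reagents that add atoms: none
Why: Catalytic hydrogenolysis cleaves the three aryl benzyl ethers and, helped by a trace of acid, the doubly benzylic carbinol C–O bond activated by its ortho-hydroxy and ortho/para-alkoxy donors, while methyl ethers and saturated chains are inert and the last stereocentre disappears.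

Compound list
1 | 4-(benzyloxy)-3-methoxybenzaldehyde (O-benzylvanillin) | COc1cc(C=O)ccc1OCc1ccccc1 | starting material
2 | [4-(benzyloxy)-3-methoxyphenyl]methanol | COc1cc(CO)ccc1OCc1ccccc1 | intermediate
3 | 1-(benzyloxy)-4-(bromomethyl)-2-methoxybenzene | COc1cc(CBr)ccc1OCc1ccccc1 | intermediate
4 | 4-methoxy-6-methyl-2H-pyran-2-one | COC1=CC(=O)OC(C)=C1 | starting material
5 | 6-(lithiomethyl)-4-methoxy-2H-pyran-2-one (extended lithium dienolate, not isolated) | COC1=CC(=O)OC(C[Li])=C1 | intermediate
6 | 6-{2-[4-(benzyloxy)-3-methoxyphenyl]ethyl}-4-methoxy-2H-pyran-2-one | COC1=CC(=O)OC(CCc2ccc(OCc3ccccc3)c(OC)c2)=C1 | intermediate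
7 | 1-(benzyloxy)-4-ethenyl-2-methoxybenzene | C=Cc1ccc(OCc2ccccc2)c(OC)c1 | intermediate
8 | 4-bromo-2,6-difluorobenzaldehyde | O=Cc1c(F)cc(Br)cc1F | starting material
9 | 2-(benzyloxy)-4-bromo-6-fluorobenzaldehyde | O=Cc1c(F)cc(Br)cc1OCc1ccccc1 | intermediate
10 | 2-(benzyloxy)-4-bromo-6-methoxybenzaldehyde | COc1cc(Br)cc(OCc2ccccc2)c1C=O | intermediate
11 | 9-{2-[4-(benzyloxy)-3-methoxyphenyl]ethyl}-9-borabicyclo[3.3.1]nonane (not isolated) | COc1cc(CCB2C3CCCC2CCC3)ccc1OCc1ccccc1 | intermediate
12 | 2-(benzyloxy)-4-{2-[4-(benzyloxy)-3-methoxyphenyl]ethyl}-6-methoxybenzaldehyde | COc1cc(CCc2ccc(OCc3ccccc3)c(OC)c2)cc(OCc2ccccc2)c1C=O | intermediate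
13 | ethynylmagnesium bromide | C#C[Mg]Br | starting material
14 | 1-{2-(benzyloxy)-4-[2-(4-benzyloxy-3-methoxyphenyl)ethyl]-6-methoxyphenyl}prop-2-yn-1-ol (racemic) | C#CC(O)c1c(OCc2ccccc2)cc(CCc2ccc(OCc3ccccc3)c(OC)c2)cc1OC | intermediate
15 | 1-{2-(benzyloxy)-4-[2-(4-benzyloxy-3-methoxyphenyl)ethyl]-6-methoxyphenyl}prop-2-yn-1-one | C#CC(=O)c1c(OCc2ccccc2)cc(CCc2ccc(OCc3ccccc3)c(OC)c2)cc1OC | intermediate
16 | 7-aroyl-1-(arylethyl)-5-methoxy-2-oxabicyclo[2.2.2]octa-5,7-dien-3-one (racemic, not isolated) | COC1=CC2(CCc3ccc(OCc4ccccc4)c(OC)c3)OC(=O)C1C=C2C(=O)c1c(OCc2ccccc2)cc(CCc2ccc(OCc3ccccc3)c(OC)c2)cc1OC | intermediate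
17 | {2-(benzyloxy)-4-[2-(4-benzyloxy-3-methoxyphenyl)ethyl]-6-methoxyphenyl}{2-[2-(4-benzyloxy-3-methoxyphenyl)ethyl]-4-methoxyphenyl}methanone | COc1ccc(C(=O)c2c(OCc3ccccc3)cc(CCc3ccc(OCc4ccccc4)c(OC)c3)cc2OC)c(CCc2ccc(OCc3ccccc3)c(OC)c2)c1 | intermediate
18 | diethyl(hydrido)silyl ether of the benzhydrol derived from 17 (racemic, not isolated) | COc1ccc(C(O[SiH](CC)CC)c2c(OCc3ccccc3)cc(CCc3ccc(OCc4ccccc4)c(OC)c3)cc2OC)c(CCc2ccc(OCc3ccccc3)c(OC)c2)c1 | intermediate
19 | 1,1-diethyl-1,3-dihydro-2,1-benzoxasilole fused on ring A, with the ring B aryl at C3, the arylethyl chain at C4 and methoxy at C6 (racemic) | COc1cc(CCc3ccc(OCc4ccccc4)c(OC)c3)c2C(c3c(OCc4ccccc4)cc(CCc4ccc(OCc5ccccc5)c(OC)c4)cc3OC)O[Si](CC)(CC)c2c1 | intermediate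
20 | 2-{[2-(benzyloxy)-4-[2-(4-benzyloxy-3-methoxyphenyl)ethyl]-6-methoxyphenyl](hydroxy)methyl}-3-[2-(4-benzyloxy-3-methoxyphenyl)ethyl]-5-methoxyphenol (racemic) | COc1cc(O)c(C(O)c2c(OCc3ccccc3)cc(CCc3ccc(OCc4ccccc4)c(OC)c3)cc2OC)c(CCc2ccc(OCc3ccccc3)c(OC)c2)c1 | intermediate
21 | CNP0079001.0, 2-{[2-hydroxy-4-[2-(4-hydroxy-3-methoxyphenyl)ethyl]-6-methoxyphenyl]methyl}-3-[2-(4-hydroxy-3-methoxyphenyl)ethyl]-5-methoxyphenol (achiral) | COc1cc(O)c(Cc2c(O)cc(CCc3ccc(O)c(OC)c3)cc2OC)c(CCc2ccc(O)c(OC)c2)c1 | target

Total step count: 13.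
Longest linear sequence: 9 steps (steps 5 to 13, from 8 through 9, 10, 12, 14, 15, 17, 19 and 20 to 21).

Steps most likely to fail

1. Step 10. The donor-substituted pyrone is a sluggish diene. Thermal oligomerisation of the terminal ynone may therefore outrun cycloaddition, and steric repulsion between the substituted C6 and the bulky aroyl group may erode the regiochemistry. The fallback gives up the cycloaddition and buys ring A as an arene; it sets out from borane 11 and aldehyde 12. B-alkyl Suzuki–Miyaura coupling of 11 with commercial 4-bromo-3-iodoanisole (COc1ccc(Br)c(I)c1) at the more reactive C–I bond (PdCl2(dppf), K3PO4, rt) should give 1-bromo-2-[2-(4-benzyloxy-3-methoxyphenyl)ethyl]-4-methoxybenzene F1. Bromine–lithium exchange (n-BuLi, THF, −78 °C) gives the aryllithium F2, which adds to 12 to give the benzhydrol F3. Dehydrogenative O-silylation of F3 with Et2SiH2 and [Ir(cod)OMe]2 comes back to the route at 18.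

2. Step 11. Hydrosilylation of the crowded, twisted carbonyl group may be too slow, or the dehydrogenative ring closure may stall through catalyst deactivation. The fallback sets out from 17 and uses the carbonyl oxygen itself as the directing group. Ketone-directed ortho C–H borylation (B2pin2, [Ir(cod)OMe]2, AsPh3, octane, 120 °C) should give the ortho-boronate ketone F4. Any stray borylation on benzyl phenyl rings is harmless, because those rings are cleaved at the end. Mild oxidation (NaBO3·4H2O, THF–H2O, rt) gives the 2-hydroxybenzophenone F5, and LiAlH4 reduction (THF, 0 °C to reflux) comes back to the route at 20.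

3. Step 13. Cleavage of the carbinol C–O bond may stay incomplete at the tetra-ortho-substituted centre, or acid-induced ionisation and oligomerisation of the hydroxybenzhydrol may occur before reduction. The fallback sets out from 20 and separates the two tasks. Ionic deoxygenation (Et3SiH, CF3CO2H, CH2Cl2, −20 to 0 °C), in which the donor-stabilised benzhydryl cation is trapped by hydride in solution rather than on a metal surface, should give the tri-O-benzyl diarylmethane F6. Plain debenzylation (H2, Pd/C, EtOAc–EtOH) then comes back to the route at 21.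

Further compounds
F1 | step 10 | 1-bromo-2-[2-(4-benzyloxy-3-methoxyphenyl)ethyl]-4-methoxybenzene | COc1ccc(Br)c(CCc2ccc(OCc3ccccc3)c(OC)c2)c1
F2 | step 10 | {2-[2-(4-benzyloxy-3-methoxyphenyl)ethyl]-4-methoxyphenyl}lithium | COc1ccc([Li])c(CCc2ccc(OCc3ccccc3)c(OC)c2)c1
F3 | step 10 | {2-(benzyloxy)-4-[2-(4-benzyloxy-3-methoxyphenyl)ethyl]-6-methoxyphenyl}{2-[2-(4-benzyloxy-3-methoxyphenyl)ethyl]-4-methoxyphenyl}methanol (racemic) | COc1ccc(C(O)c2c(OCc3ccccc3)cc(CCc3ccc(OCc4ccccc4)c(OC)c3)cc2OC)c(CCc2ccc(OCc3ccccc3)c(OC)c2)c1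
F4 | step 11 | benzophenone 17 bearing a pinacol boronate at the free ortho position of ring A | COc1cc(B2OC(C)(C)C(C)(C)O2)c(C(=O)c2c(OCc3ccccc3)cc(CCc3ccc(OCc4ccccc4)c(OC)c3)cc2OC)c(CCc2ccc(OCc3ccccc3)c(OC)c2)c1
F5 | step 11 | benzophenone 17 bearing a hydroxyl at the free ortho position of ring A | COc1cc(O)c(C(=O)c2c(OCc3ccccc3)cc(CCc3ccc(OCc4ccccc4)c(OC)c3)cc2OC)c(CCc2ccc(OCc3ccccc3)c(OC)c2)c1
F6 | step 13 | 2-{[2-(benzyloxy)-4-[2-(4-benzyloxy-3-methoxyphenyl)ethyl]-6-methoxyphenyl]methyl}-3-[2-(4-benzyloxy-3-methoxyphenyl)ethyl]-5-methoxyphenol | COc1cc(O)c(Cc2c(OCc3ccccc3)cc(CCc3ccc(OCc4ccccc4)c(OC)c3)cc2OC)c(CCc2ccc(OCc3ccccc3)c(OC)c2)c1
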